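**Assumption:** the SMILES is read as the (2S) enantiomer; compounds 1, 4, 5 and all named reagents and catalysts are catalogue items.

## Retrosynthetic overview

1. Target ⇒ in one flask: catalyst-controlled 6-endo oxa-Michael closure of a 3′,6′-dihydroxy-2′,4′-dimethoxychalcone (ring C, C2 stereocentre), which is itself formed by thermal 4π-opening/6π-closure of a 4-dienyl-4-hydroxy-3-methoxycyclobutenone (ring A built de novo with all four oxygens in place).
2. Cyclobutenone ⇒ methyl semisquarate + β-lithiated (1E,4E)-1-aryl-5-methoxypenta-1,4-dien-3-one (1,2-addition at the non-vinylogous C=O).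
3. Methyl semisquarate ⇒ dimethyl squarate; dienone ⇒ veratraldehyde + 4,4-dimethoxybutan-2-one.
4. Ring order: ring B is bought; ring A, then ring C, close in the last operation.

## Route

**Step 1**
Reactants: 1 dimethyl squarate (3,4-dimethoxycyclobut-3-ene-1,2-dione)
Product: 3 methyl semisquarate (3-methoxycyclobut-3-ene-1,2-dione), via hydroxycyclobutenone 2 (not isolated)
Conditions: LiAlH(Ot-Bu)3 (1.05 equiv), THF, −78 → −20 °C; cold 1 M HCl work-up; crude 2, conc. HCl (cat.), CH2Cl2, rt
Reagents that add atoms: water, O (from the aqueous acid; it becomes the new C=O oxygen while the 4-OH leaves as water)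
Why: Mono-1,2-reduction of one of the two equivalent vinylogous-ester carbonyls by the bulky alkoxyaluminium hydride gives racemic carbinol 2, and acid-catalysed allylic transposition/hemiketal collapse (loss of MeOH) gives the dione 3 and erases that stereocentre; this is the semisquarate synthesis known for the diisopropyl ester.

**Step 2**
Reactants: 4 3,4-dimethoxybenzaldehyde (veratraldehyde); 5 4,4-dimethoxybutan-2-one
Product: 7 (1E,4E)-1-(3,4-dimethoxyphenyl)-5-methoxypenta-1,4-dien-3-one, via keto acetal 6 (not isolated)
Conditions: NaOH (10 % aq., 0.3 equiv), MeOH, 0 °C → rt; work-up; crude 6, PPTS (2 mol %), toluene, 110 °C, MeOH distilled off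
Reagents that add atoms: none
Why: Claisen–Schmidt aldol condensation at the methyl group of 5 (E1cB dehydration, E-enone), then acid-catalysed loss of MeOH from the β-keto acetal gives the conjugated β-methoxy enone in its thermodynamic E geometry; no stereocentre is formed.

**Step 3**
Reactants: 7 (1E,4E)-1-(3,4-dimethoxyphenyl)-5-methoxypenta-1,4-dien-3-one; 3 methyl semisquarate
Product: 9 4-[(1E,4E)-5-(3,4-dimethoxyphenyl)-1-methoxy-3-oxopenta-1,4-dien-1-yl]-4-hydroxy-3-methoxycyclobut-2-en-1-one (racemic carbinol), via vinyllithium 8 (not isolated)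
Conditions: LiTMP (1.05 equiv, from TMPH + n-BuLi), THF, −100 °C, 7 added to the base, 20 min; then 3, −100 → −78 °C; AcOH quench at −78 °C
Reagents that add atoms: none
Why: Proposed new method: chelation-directed β-vinylic lithiation followed by 1,2-carbonyl addition — 7 has no enolisable sp3 C–H, and its C1–H is acidified by the α-oxygen and sits cis to the C=O, so the hindered amide removes it with retention to give the internally chelated vinyllithium 8, which adds to the more electrophilic, non-vinylogous carbonyl of 3 (the one next to C–OMe); the closest known chemistry is the β-lithiation of (E)-3-methoxyacrylates at ≤ −90 °C with carbonyl trapping, and the 1,2-addition of alkenyllithiums to semisquarate esters; the new carbinol stereocentre is racemic and is erased in step 4.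

**Step 4**
Reactants: 9 4-[(1E,4E)-5-(3,4-dimethoxyphenyl)-1-methoxy-3-oxopenta-1,4-dien-1-yl]-4-hydroxy-3-methoxycyclobut-2-en-1-one
Product: 12 (2S)-2-(3,4-dimethoxyphenyl)-6-hydroxy-5,7-dimethoxychroman-4-one (target), via dienylketene 10 (not isolated), via hydroquinone chalcone 11 (not isolated)
Conditions: degassed toluene (0.02 M), Ar, 110 °C, 1 h; cool to −25 °C, add quinidine- or quinine-derived 3,5-bis(trifluoromethyl)phenyl thiourea (epi-9-amino-9-deoxy series, 10 mol %; the pseudo-enantiomer that gives 12), 48–72 h; AcOH quench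
Reagents that add atoms: none
Why: Proposed new method: one-pot Moore-type cyclobutenone ring expansion followed by asymmetric intramolecular oxa-Michael addition — conrotatory 4π-opening (OH rotates outward, dienyl inward) gives ketene 10, whose 6π-electrocyclisation and tautomerisation give chalcone 11 (ring A: ketene carbon → C8a–OH, carbinol carbon → C6–OH, the two OMe-bearing carbons → C7 and C5); on cooling, the quinuclidine of the catalyst deprotonates the chelated 8a-OH while the thiourea binds the enone C=O, and the phenoxide closes 6-endo-trig on one face of the β-carbon (ring C) to set C2 as S; the closest known reactions are the thermolysis of 4-alkenyl-4-hydroxycyclobutenones to hydroquinones and cinchona-thiourea oxa-Michael cyclisations of 2′-hydroxychalcone-type enones; the sense of induction is not known for this substrate, so it is checked by CD in a pilot run; the step is a pure isomerisation (C19H20O7 → C19H20O7).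

## Compound list

1 | dimethyl squarate (3,4-dimethoxycyclobut-3-ene-1,2-dione) | COC1=C(OC)C(=O)C1=O | starting material
2 | 4-hydroxy-2,3-dimethoxycyclobut-2-en-1-one (racemic) | COC1=C(OC)C(O)C1=O | intermediate
3 | methyl semisquarate (3-methoxycyclobut-3-ene-1,2-dione) | COC1=CC(=O)C1=O | intermediate
4 | 3,4-dimethoxybenzaldehyde (veratraldehyde) | COc1ccc(C=O)cc1OC | starting material
5 | 4,4-dimethoxybutan-2-one | CC(=O)CC(OC)OC | starting material
6 | (E)-1-(3,4-dimethoxyphenyl)-5,5-dimethoxypent-1-en-3-one | COC(OC)CC(=O)/C=C/c1ccc(OC)c(OC)c1 | intermediate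
7 | (1E,4E)-1-(3,4-dimethoxyphenyl)-5-methoxypenta-1,4-dien-3-one | CO/C=C/C(=O)/C=C/c1ccc(OC)c(OC)c1 | intermediate
8 | [(4E)-5-(3,4-dimethoxyphenyl)-1-methoxy-3-oxopenta-1,4-dien-1-yl]lithium, Li cis to the C=O | [Li]/C(OC)=C\C(=O)/C=C/c1ccc(OC)c(OC)c1 | intermediate
9 | 4-[(1E,4E)-5-(3,4-dimethoxyphenyl)-1-methoxy-3-oxopenta-1,4-dien-1-yl]-4-hydroxy-3-methoxycyclobut-2-en-1-one (racemic at C4 of the ring) | COC1=CC(=O)C1(O)/C(OC)=C\C(=O)/C=C/c1ccc(OC)c(OC)c1 | intermediate
10 | 9-(3,4-dimethoxyphenyl)-4-hydroxy-3,5-dimethoxynona-1,3,5,8-tetraene-1,7-dione (dienylketene) | O=C=C/C(OC)=C(O)\C(OC)=C/C(=O)/C=C/c1ccc(OC)c(OC)c1 | intermediate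
11 | (E)-1-(3,6-dihydroxy-2,4-dimethoxyphenyl)-3-(3,4-dimethoxyphenyl)prop-2-en-1-one | COc1cc(O)c(C(=O)/C=C/c2ccc(OC)c(OC)c2)c(OC)c1O | intermediate
12 | (2S)-2-(3,4-dimethoxyphenyl)-6-hydroxy-5,7-dimethoxychroman-4-one | COc1ccc([C@@H]2CC(=O)c3c(cc(OC)c(O)c3OC)O2)cc1OC | target

## Step count and risks

Total steps: 4 (steps 1 and 2 run in parallel). Longest linear sequence: 3 (1 → 3 → 9 → 12, or 4/5 → 7 → 9 → 12).

**Most likely to fail, in order:**

**Step 4.** The ring expansion is standard chemistry. The weak point is the enantioselectivity of the oxa-Michael closure on an unactivated, electron-rich chalcone: both the level and the sense of induction are unproven, there may be uncatalysed closure during the 110 °C stage, and the product can slowly racemise under base through ring opening. The hydroquinone 11 is also air-sensitive.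

The fallback sets out from 9 and comes back at 12. Heat 9 in toluene as above, then add DBU (5 mol %) at rt to obtain the racemic flavanone F1. Resolve it by kinetic resolution through asymmetric transfer hydrogenation ([Cp*RhCl2]2/(R,R)-TsDPEN, HCO2H/Et3N 5:2, EtOAc, rt, stopped near 52 % conversion). By the usual aryl-ketone model this catalyst makes the (4R)-carbinol and so should consume the (2R)-ketone as the cis-(2R,4R)-flavan-4-ol F2. F2 is removed by chromatography, leaving (2S)-12, with a maximum yield of 50 %.

**Step 3.** The vinyllithium 8 may add to unreacted 7, the amide base may add to 7, or lithiation may be incomplete. Compound 9 can also rest as its reversible ring-chain (cyclic hemiketal) tautomer.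

The fallback sets out from 3 and comes back at 9. Commercial (E)-3,4-dimethoxycinnamaldehyde and ethynylmagnesium bromide give (E)-1-(3,4-dimethoxyphenyl)pent-1-en-4-yn-3-ol F3. Two equivalents of n-BuLi give its dilithio derivative F4, which adds through the acetylide carbon to the same carbonyl of 3 to give, after AcOH quench, the alkynyl diol F5. MnO2 oxidises only the secondary allylic/propargylic alcohol to the ynone F6. Conjugate addition of MeOH (DABCO cat., 0 °C) at the ynone β-carbon then gives 9. Any enol-ether geometric isomer formed converges in step 4, because both close onto the same carbon.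

**Step 2.** The β-methoxy enone is hydrolytically labile, and MeOH loss or the regiochemistry of the condensation may be incomplete.

The fallback sets out from 4 and comes back at 7. The lithium enolate F7 of commercial (E)-4-methoxybut-3-en-2-one (LDA, THF, −78 °C) undergoes a directed aldol addition to 4 and gives, after AcOH quench, the aldol (E)-1-(3,4-dimethoxyphenyl)-1-hydroxy-5-methoxypent-4-en-3-one F8. MsCl/Et3N converts it to the mesylate F9, and DBU-induced E1cB elimination gives 7 without any acid, which would otherwise cyclise F8 to a dihydropyranone.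

## Further compounds

F1 | step 4 | racemic 2-(3,4-dimethoxyphenyl)-6-hydroxy-5,7-dimethoxychroman-4-one | COc1ccc(C2CC(=O)c3c(cc(OC)c(O)c3OC)O2)cc1OC
F2 | step 4 | (2R,4R)-2-(3,4-dimethoxyphenyl)-5,7-dimethoxychromane-4,6-diol | COc1ccc([C@H]2C[C@@H](O)c3c(cc(OC)c(O)c3OC)O2)cc1OC
F3 | step 3 | (E)-1-(3,4-dimethoxyphenyl)pent-1-en-4-yn-3-ol (racemic) | C#CC(O)/C=C/c1ccc(OC)c(OC)c1
F4 | step 3 | dilithio derivative (alkoxide/acetylide) of F3 | [Li]C#CC(O[Li])/C=C/c1ccc(OC)c(OC)c1
F5 | step 3 | 4-hydroxy-4-[(E)-5-(3,4-dimethoxyphenyl)-3-hydroxypent-4-en-1-yn-1-yl]-3-methoxycyclobut-2-en-1-one | COC1=CC(=O)C1(O)C#CC(O)/C=C/c1ccc(OC)c(OC)c1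
F6 | step 3 | 4-hydroxy-4-[(E)-5-(3,4-dimethoxyphenyl)-3-oxopent-4-en-1-yn-1-yl]-3-methoxycyclobut-2-en-1-one | COC1=CC(=O)C1(O)C#CC(=O)/C=C/c1ccc(OC)c(OC)c1
F7 | step 2 | lithium (E)-4-methoxybuta-1,3-dien-2-olate | [Li]OC(=C)/C=C/OC
F8 | step 2 | (E)-1-(3,4-dimethoxyphenyl)-1-hydroxy-5-methoxypent-4-en-3-one (racemic) | CO/C=C/C(=O)CC(O)c1ccc(OC)c(OC)c1
F9 | step 2 | (E)-1-(3,4-dimethoxyphenyl)-5-methoxy-3-oxopent-4-en-1-yl methanesulfonate | CO/C=C/C(=O)CC(OS(C)(=O)=O)c1ccc(OC)c(OC)c1
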